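I will reckon this flask from its two ends and join them, taking the start from the grey run and the end from the charges.

| setting | grey | flask |
|---|---|---|
| G | 0.77 M | 0.77 M |
| E | 0.92 M | 0.616 M |
| remark | run made earlier |  |
| time |  | 4.0 d |
| volume of the second phase over the first |  | 0.50 |

grey run (percent of the G charged)

| time / h | J / % |
|---|---|
| 1.50 | 0 |
| 4.00 | 1.4 |
| 8.00 | 4.3 |
| 12.0 | 7.3 |
| 20.0 | 13.7 |
| 25.0 | 19.4 |
| 30.0 | 23.2 |

(each reading ± 0.5 percentage points)

- in the second phase: E; everything else is in the first
- charges count per volume of the first phase; a concentration in a rate is the amount of a species over the volume of its own phase; every rate counts per litre of the first phase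
- the earlier runs hold the two phases in the same ratio of volumes as the flask asked about

- alpha: doubling the amount of E, all else as stated
- epsilon: doubling the transfer coefficient of E, all else as stated

* the J standing at 4.0 d, as a percentage of the G charged
* the change that raises the amount of J at 4.0 d, in percent of the G charged most ("none" if none brings more than 2 percentage points) (alpha / epsilon / none)
* amount of J at 4.0 d, in percent of the G charged, after epsilon

Which end comes first? The late one. The flask holds 0.616 M of E against 0.77 M of G, so E is the limiting reagent and the charges allow J up to 80.0% of the G charged.

And the early end? The grey run climbs in a nearly straight line from 8.00 h to 30.0 h. That slope gives 5.79 d for τ, the time the E charge would last at that rate of making J. It is a reading and carries the scatter. Traced back, the line reaches zero at a lag of 2.99 h.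

How do you join them? I let J rise exponentially towards the cap with time constant τ, starting after the lag. That gives my 39.0%.

But the grey line does not bend, so why should yours? Because the grey run stopped at 30.0 h, well short of τ, while this flask runs to 0.690 of τ.

And the changes? Doubling E doubles J in my picture, to 78.0%. If the lag is E filling the first phase, doubling transfer halves it, and because the lag is far shorter than τ, I get 39.5%, a gain of 0.50 percentage points. So I choose alpha.

The forecast says 55%, alpha and 62%, with the ground “Doubling E lifts both the rate and the cap, so it wins in most pictures.” Its two amounts lie above mine, and its choice is the same.

With L the reagent in the first phase, the steps are: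

    L ⇌ E, rate k1*([L] - [E]/K1) per volume of the first phase (partition coefficient = 1.91, kL = 1.36 × 10⁻⁵ s⁻¹)
    G + L ⇌ J (K = 6.30 M⁻¹, k = 1.00 × 10⁻⁵ M⁻¹ s⁻¹)

The flask gives 36.9%, with alpha best at a gain of 24 points, and 38.4% after epsilon. Left for 40.0 d, this flask stands at 45.9%, less than the cap of 80.0%. Read backward through my curve, its 36.9% gives τ as 6.25 d, beside the 5.79 d read from the grey run. Going back to that grey reading of 5.79 d, not the value read backward, and taking it inversely proportional to G, an assumption of mine, makes τ 14.4 d for the neighbour with 0.31 M of G, and the curve then gives 46.9% of its G, where that neighbour stands at 44.9%.

All runs are simulated for substances that don't exist; scatter was added.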